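Colleague, the quick number for Sunday's flask starts from the capture ceiling φ, the share of the substrate that the charge of second nucleophile can turn into other capture product at one to one, which is 60.0%.

| flask | substrate | first nucleophile | second nucleophile | protic impurity | remark | time |
|---|---|---|---|---|---|---|
| Sunday's | 0.050 M | 0.090 M | 0.030 M | 0.050 M | the very flask that is asked about, followed so far |  |
| Tuesday's | 0.050 M | 0.090 M | 0.030 M | 0.034 M | run made earlier |  |
| flask | 0.050 M | 0.0900 M | 0.0300 M | 0.0500 M |  | 8.0 h |

Sunday's run (percent of the substrate charged)

| time / min | target / % | other capture product / % |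
|---|---|---|
| 6.00 | 1.1 | 3.9 |
| 20.0 | 3.5 | 14.8 |
| 30.0 | 5.5 | 22.3 |
| 50.0 | 5.5 | 35.7 |
| 80.0 | 6.4 | 47.0 |
| 90.0 | 6.6 | 51.9 |

Tuesday's run (percent of the substrate charged)

| time / h | target / % | other capture product / % |
|---|---|---|
| 0.417 | 4.8 | 18.4 |
| 1.00 | 5.4 | 41.1 |
| 2.00 | 11.8 | 57.0 |
| 3.00 | 20.9 | 60.1 |
| 4.00 | 27.1 | 60.4 |
| 6.00 | 32.3 | 59.6 |

(readings scatter by 1 percentage point)

- ratio of target to other capture product at 80 s
- ratio of target to other capture product at 25 min
- ratio of target to other capture product at 8.0 h
- which of target and other capture product there is more of at 8.0 h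

- the numbers in the tables scatter with a standard deviation of 1 percentage point

Second nucleophile is the limiting reagent of that capture, charged at 0.0300 M against 0.050 M of substrate. Tuesday's run, with the same two charges, reads 60.1% of other capture product at 3.00 h and 59.6% at 6.00 h, while Sunday's flask reads 51.9% at 90.0 min, still below φ. With other capture product at φ, target has the room that remains, 40.0%, so on that assumption the ratio at 8.0 h comes to at most 0.667, with other capture product ahead. This reckoning commits to that bound and gives no point value. For 25 min, the nearest of Sunday's readings, with their scatter, give a ratio of 0.236 at 20.0 min and 0.247 at 30.0 min. The first reading comes at 6.00 min, later than 80 s, so the earliest ratio is not read at all.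

The forecast goes further, with 0.26 at 80 s, 0.24 at 25 min and 0.55 at 8.0 h, in a range from 0.25 to 0.67: “Other capture product leads either way.”

The flask gives 1.84, 0.236 and 0.544 at those times, with other capture product ahead.

    second nucleophile + intermediate → other capture product (k = 4000 L mol⁻¹ h⁻¹)
    first nucleophile + protic impurity → quenched reagent (k = 1.00 L mol⁻¹ h⁻¹)
    first nucleophile + intermediate ⇌ target (K = 92.0 L mol⁻¹, k = 3400 L mol⁻¹ h⁻¹)
    substrate → intermediate (k = 0.620 h⁻¹)

Target and other capture product stand level at 4.65 min, later than 80 s and earlier than the first reading at 6.00 min, so target's lead at 80 s lies before the readings begin. At 8.0 h, other capture product holds 60.0%, level with φ, and target 32.6%, inside the room. In the neighbour flask with 0.085 M of substrate, φ falls to 35.3% and other capture product stands at 35.3%, so the room grows to 64.7%, of which target holds 48.1%.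

The readings are calculated for substances that don't exist; scatter was added.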